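**Plan** (benzofuran numbering: O1, C2, C3, C3a, C4 to C7, C7a)

- Retrosynthesis: the C7–CH2 bond to pyrone C3 is cut first (ortho-quinone methide plus pyrone), then the C5–acyl bond (aryllithium plus Weinreb amide), then in one operation C3–C2, O1–C7a and C7–CH2N, which leads back to a 3-bromo-2-fluorobenzyl chloride and a γ-bromo enol benzoate made from methacrolein.
- Forward: the benzene ring is bought as 5-fluororesorcinol and dressed (CHO, two methoxymethyl ethers, Br); the furan ring closes in the key step; the acyl chain is joined at C5; the pyrone ring is made separately from a β-keto ester and joined last.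
- Enabling feature: C7a and C7 are neighbouring carbons of the benzene ring that carry O1 and the methylene bridge, with the C6 oxygen beside C7 and the C3a side chain beside C7a. An aryne across C7–C7a can therefore take up the side-chain alkoxide at C7a and a carbon electrophile at C7 in one pass.
- Stereochemistry: C2 (R) is set by ligand-controlled copper-catalysed SN2′ alkylation in the stage that forms C3–C2; the acyl α-centre (R) comes from (R)-2-methylbutanoic acid and is carried through without enolising conditions.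

Key step: step 7

Assumption: the (S,S) ligand is taken to give the R ester by analogy with 3-bromopropenyl benzoate; if the sense of induction is opposite, the (R,R) ligand is used.

**Step 1**
Reactants: 1 5-fluorobenzene-1,3-diol
Product: 3 2-fluoro-4,6-dihydroxybenzaldehyde, via iminium chloride 2 (not isolated)
Conditions: POCl3, DMF, MeCN, 0 to 25 °C; then H2O, 50 °C
Reagents that add atoms: N,N-dimethylformamide CN(C)C=O; water O
Why: Vilsmeier–Haack formylation of a resorcinol goes para to one hydroxyl and ortho to the other rather than between the two, as with orcinol, which places the formyl group next to fluorine; no stereocentre.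

**Step 2**
Reactants: 3 2-fluoro-4,6-dihydroxybenzaldehyde
Product: 4 2-fluoro-4,6-bis(methoxymethoxy)benzaldehyde
Conditions: MOMCl, i-Pr2NEt, CH2Cl2, 0 to 40 °C
Reagents that add atoms: chloromethyl methyl ether COCCl
Why: O-alkylation of both phenols gives base-stable methoxymethyl ethers that tolerate the organometallic steps, direct the later lithiation and leave under mild acid.

**Step 3**
Reactants: 4 2-fluoro-4,6-bis(methoxymethoxy)benzaldehyde
Product: 5 3-bromo-2-fluoro-4,6-bis(methoxymethoxy)benzaldehyde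
Conditions: NBS, MeCN, 0 °C
Reagents that add atoms: N-bromosuccinimide O=C1CCC(=O)N1Br
Why: Electrophilic aromatic bromination should go to the position para to one ether and next to fluorine (the future C7) and not to the hindered position between the two ethers, as in the C5 bromination of 2,4-dialkoxybenzaldehydes.

**Step 4**
Reactants: 5 3-bromo-2-fluoro-4,6-bis(methoxymethoxy)benzaldehyde
Product: 6 [3-bromo-2-fluoro-4,6-bis(methoxymethoxy)phenyl]methanol
Conditions: NaBH4, MeOH, 0 °C
Reagents that add atoms: none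
Why: Borohydride reduction of the aldehyde; aryl halides and acetals are inert.

**Step 5**
Reactants: 6 [3-bromo-2-fluoro-4,6-bis(methoxymethoxy)phenyl]methanol
Product: 7 2-bromo-4-(chloromethyl)-3-fluoro-1,5-bis(methoxymethoxy)benzene
Conditions: NCS, PPh3, THF, −20 to 0 °C
Reagents that add atoms: N-chlorosuccinimide O=C1CCC(=O)N1Cl
Why: Appel-type chlorination of the benzylic alcohol under neutral conditions spares the acid-labile ethers; the chloride is used at once.

**Step 6**
Reactants: 8 2-methylprop-2-enal (methacrolein)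
Product: 9 (E)-3-bromo-2-methylprop-1-en-1-yl benzoate
Conditions: PhCOBr, CH2Cl2, 0 to 25 °C
Reagents that add atoms: benzoyl bromide O=C(Br)c1ccccc1
Why: Conjugate (1,4) addition of an acyl bromide to an enal, as known for acrolein, gives the γ-bromo enol ester; the E isomer (benzoyloxy anti to CH2Br) should prevail under the equilibrating conditions and is purified.

**Step 7**
Reactants: 7 2-bromo-4-(chloromethyl)-3-fluoro-1,5-bis(methoxymethoxy)benzene; 9 (E)-3-bromo-2-methylprop-1-en-1-yl benzoate
Product: 16 1-[(2R)-4,6-bis(methoxymethoxy)-2-(prop-1-en-2-yl)-2,3-dihydro-1-benzofuran-7-yl]-N,N-dimethylmethanamine, via Grignard reagent 10 (not isolated), via allylic benzoate 11 (not isolated), via lithium alkoxide 12 (not isolated), via fluoroaryllithium 13 (not isolated), via aryne 14 (not isolated), via aryllithium 15 (not isolated)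
Conditions: Mg, Et2O, 0 °C; then 9, CuBr·SMe2 (5 mol%), (S,S)-Taniaphos, i.e. 1-[(dimethylamino)(2-diphenylphosphinophenyl)methyl]-2-(diphenylphosphino)ferrocene (6 mol%), t-BuOMe, −75 °C; then MeLi (2.2 equiv), THF, −78 °C; then t-BuLi (2.1 equiv), −78 to 25 °C; then [CH2=NMe2]I, −78 to 25 °C
Reagents that add atoms: N,N-dimethylmethyleneiminium iodide C=[N+](C)C.[I-]
Why: Proposed new method: the merger in one flask has not been described, and the alkylation stage extends the copper/Taniaphos hetero-allylic asymmetric alkylation of 3-bromopropenyl esters by alkyl Grignard reagents (closest known reaction type) to a benzylic Grignard reagent and a 2-methyl substrate. The cuprate formed from 10 adds anti to bromide in the SN2′ sense at the oxygen-bearing alkene carbon of 9 (σ-allyl trivalent copper, then reductive elimination), which forms C3–C2, turns the bromomethyl end into the isopropenyl group and sets C2 as R under control of the ligand. MeLi frees alkoxide 12, bromine–lithium exchange at C7 and loss of LiF across C7–C7a give aryne 14, and the alkoxide closes the furan ring on C7a in a 5-exo-dig addition (O1–C7a), modelled on the known aryne ring closure of 2-(halophenyl)ethoxides. Two elements direct the addition to C7a: the two-atom tether from C3a reaches only this carbon, and the C6 methoxymethoxy group beside C7 polarises the aryne so that the nucleophile enters at the distal carbon and the carbanion develops at C7 next to oxygen. Aryllithium 15 is then captured by the iminium salt, so the aryne has taken up O1 and the bridge carbon on neighbouring ring carbons and C5 is left as the only ring C–H. The step needs SN2′ over SN2 selectivity, high facial selectivity on a geometrically pure E enol ester and an aryl bromide that survives until t-BuLi is added; the low temperature, the copper catalyst and the inertness of aryl bromides to Grignard reagents and MeLi at −78 °C should secure these.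

**Step 8**
Reactants: 17 (2R)-2-methylbutanoic acid
Product: 18 (2R)-N-methoxy-N,2-dimethylbutanamide
Conditions: MeNH(OMe)·HCl, EDC·HCl, HOBt, i-Pr2NEt, CH2Cl2, 0 to 25 °C
Reagents that add atoms: N,O-dimethylhydroxylamine hydrochloride CNOC.Cl
Why: Carbodiimide amide coupling gives the Weinreb amide without touching the α-stereocentre.

**Step 9**
Reactants: 16 1-[(2R)-4,6-bis(methoxymethoxy)-2-(prop-1-en-2-yl)-2,3-dihydro-1-benzofuran-7-yl]-N,N-dimethylmethanamine; 18 (2R)-N-methoxy-N,2-dimethylbutanamide
Product: 20 (2R)-1-[(2R)-7-[(dimethylamino)methyl]-4,6-bis(methoxymethoxy)-2-(prop-1-en-2-yl)-2,3-dihydro-1-benzofuran-5-yl]-2-methylbutan-1-one, via aryllithium 19 (not isolated)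
Conditions: s-BuLi, TMEDA, THF, −78 °C; then 18, −78 to 0 °C
Reagents that add atoms: none
Why: Directed ortho-lithiation at C5, the only ring C–H and flanked by two methoxymethoxy groups, followed by Weinreb ketone synthesis; the stable tetrahedral adduct prevents over-addition and keeps the ketone masked until work-up, so the R α-centre should be retained.

**Step 10**
Reactants: 20 (2R)-1-[(2R)-7-[(dimethylamino)methyl]-4,6-bis(methoxymethoxy)-2-(prop-1-en-2-yl)-2,3-dihydro-1-benzofuran-5-yl]-2-methylbutan-1-one
Product: 21 (2R)-1-[(2R)-7-[(dimethylamino)methyl]-4,6-dihydroxy-2-(prop-1-en-2-yl)-2,3-dihydro-1-benzofuran-5-yl]-2-methylbutan-1-one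
Conditions: 2 M HCl, MeOH, 25 °C; NaHCO3 (aq) work-up at 0 °C
Reagents that add atoms: none
Why: Acid-catalysed acetal exchange removes both methoxymethyl ethers (those ortho to a ketone are labile), while the protonated amine, the allylic ring ether and the isopropenyl group should survive at 25 °C.

**Step 11**
Reactants: 22 methyl 3-oxopentanoate; 23 N-methoxy-N-methylpropanamide
Product: 25 methyl 4-methyl-3,5-dioxoheptanoate, via dianion 24 (not isolated)
Conditions: NaH, THF, 0 °C; then n-BuLi, 0 °C; then 23, −78 to 0 °C; aq. HCl work-up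
Reagents that add atoms: none
Why: The β-keto ester dianion is acylated at its more reactive γ-carbon by the Weinreb amide (Claisen-type C-acylation), which installs the propanoyl group on the carbon that becomes C5 of the pyrone.

**Step 12**
Reactants: 25 methyl 4-methyl-3,5-dioxoheptanoate
Product: 26 6-ethyl-4-hydroxy-5-methyl-2H-pyran-2-one
Conditions: DBU, toluene, 110 °C; aq. HCl work-up
Reagents that add atoms: none
Why: Base-mediated lactonisation of the C5 enol onto the ester with loss of methanol is the standard route from 3,5-diketo esters to 4-hydroxy-2-pyrones.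

**Step 13**
Reactants: 21 (2R)-1-[(2R)-7-[(dimethylamino)methyl]-4,6-dihydroxy-2-(prop-1-en-2-yl)-2,3-dihydro-1-benzofuran-5-yl]-2-methylbutan-1-one; 26 6-ethyl-4-hydroxy-5-methyl-2H-pyran-2-one
Product: 28 3-{[(2R)-4,6-dihydroxy-5-[(2R)-2-methylbutanoyl]-2-(prop-1-en-2-yl)-2,3-dihydro-1-benzofuran-7-yl]methyl}-6-ethyl-4-hydroxy-5-methyl-2H-pyran-2-one (CNP0199358.1), via quinone methide 27 (not isolated)
Conditions: 1,4-dioxane, 90 °C
Reagents that add atoms: none
Why: Thermal loss of dimethylamine from the phenolic Mannich base gives the ortho-quinone methide, which is trapped at its exocyclic carbon by the nucleophilic C3 of the 4-hydroxy-2-pyrone in a Michael addition that restores the aromatic ring; no stereocentre is touched.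

**Compound list**

1 | 5-fluorobenzene-1,3-diol | Oc1cc(O)cc(F)c1 | starting material
2 | (2-fluoro-4,6-dihydroxybenzylidene)dimethylammonium chloride (not isolated) | C[N+](C)=Cc1c(O)cc(O)cc1F.[Cl-] | intermediate
3 | 2-fluoro-4,6-dihydroxybenzaldehyde | O=Cc1c(O)cc(O)cc1F | intermediate
4 | 2-fluoro-4,6-bis(methoxymethoxy)benzaldehyde | O=Cc1c(OCOC)cc(OCOC)cc1F | intermediate
5 | 3-bromo-2-fluoro-4,6-bis(methoxymethoxy)benzaldehyde | O=Cc1c(OCOC)cc(OCOC)c(Br)c1F | intermediate
6 | [3-bromo-2-fluoro-4,6-bis(methoxymethoxy)phenyl]methanol | OCc1c(OCOC)cc(OCOC)c(Br)c1F | intermediate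
7 | 2-bromo-4-(chloromethyl)-3-fluoro-1,5-bis(methoxymethoxy)benzene | ClCc1c(OCOC)cc(OCOC)c(Br)c1F | intermediate
8 | 2-methylprop-2-enal (methacrolein) | C=C(C)C=O | starting material
9 | (E)-3-bromo-2-methylprop-1-en-1-yl benzoate | BrC/C(C)=C/OC(=O)c1ccccc1 | intermediate
10 | {[3-bromo-2-fluoro-4,6-bis(methoxymethoxy)phenyl]methyl}magnesium chloride (not isolated) | Cl[Mg]Cc1c(OCOC)cc(OCOC)c(Br)c1F | intermediate
11 | (2R)-1-[3-bromo-2-fluoro-4,6-bis(methoxymethoxy)phenyl]-3-methylbut-3-en-2-yl benzoate (not isolated) | C=C(C)[C@H](OC(=O)c1ccccc1)Cc1c(OCOC)cc(OCOC)c(Br)c1F | intermediate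
12 | lithium (2R)-1-[3-bromo-2-fluoro-4,6-bis(methoxymethoxy)phenyl]-3-methylbut-3-en-2-olate (not isolated) | C=C(C)[C@H]([O-])Cc1c(OCOC)cc(OCOC)c(Br)c1F.[Li+] | intermediate
13 | lithium (2R)-1-[2-fluoro-3-lithio-4,6-bis(methoxymethoxy)phenyl]-3-methylbut-3-en-2-olate (not isolated) | C=C(C)[C@H]([O-])Cc1c(OCOC)cc(OCOC)c([Li])c1F.[Li+] | intermediate
14 | lithium (2R)-1-[2,3-didehydro-4,6-bis(methoxymethoxy)phenyl]-3-methylbut-3-en-2-olate, the aryne across C7–C7a (not isolated) | C=C(C)[C@H]([O-])CC1=C(OCOC)C=C(OCOC)C#C1.[Li+] | intermediate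
15 | [(2R)-4,6-bis(methoxymethoxy)-2-(prop-1-en-2-yl)-2,3-dihydro-1-benzofuran-7-yl]lithium (not isolated) | C=C(C)[C@H]1Cc2c(OCOC)cc(OCOC)c([Li])c2O1 | intermediate
16 | 1-[(2R)-4,6-bis(methoxymethoxy)-2-(prop-1-en-2-yl)-2,3-dihydro-1-benzofuran-7-yl]-N,N-dimethylmethanamine | C=C(C)[C@H]1Cc2c(OCOC)cc(OCOC)c(CN(C)C)c2O1 | intermediate
17 | (2R)-2-methylbutanoic acid | CC[C@@H](C)C(=O)O | starting material
18 | (2R)-N-methoxy-N,2-dimethylbutanamide | CC[C@@H](C)C(=O)N(C)OC | intermediate
19 | [(2R)-7-[(dimethylamino)methyl]-4,6-bis(methoxymethoxy)-2-(prop-1-en-2-yl)-2,3-dihydro-1-benzofuran-5-yl]lithium (not isolated) | C=C(C)[C@H]1Cc2c(OCOC)c([Li])c(OCOC)c(CN(C)C)c2O1 | intermediate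
20 | (2R)-1-[(2R)-7-[(dimethylamino)methyl]-4,6-bis(methoxymethoxy)-2-(prop-1-en-2-yl)-2,3-dihydro-1-benzofuran-5-yl]-2-methylbutan-1-one | C=C(C)[C@H]1Cc2c(OCOC)c(C(=O)[C@H](C)CC)c(OCOC)c(CN(C)C)c2O1 | intermediate
21 | (2R)-1-[(2R)-7-[(dimethylamino)methyl]-4,6-dihydroxy-2-(prop-1-en-2-yl)-2,3-dihydro-1-benzofuran-5-yl]-2-methylbutan-1-one | C=C(C)[C@H]1Cc2c(O)c(C(=O)[C@H](C)CC)c(O)c(CN(C)C)c2O1 | intermediate
22 | methyl 3-oxopentanoate | CCC(=O)CC(=O)OC | starting material
23 | N-methoxy-N-methylpropanamide | CCC(=O)N(C)OC | starting material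
24 | sodium lithium 2,4-dianion of methyl 3-oxopentanoate (not isolated) | CC=C([O-])C=C([O-])OC.[Na+].[Li+] | intermediate
25 | methyl 4-methyl-3,5-dioxoheptanoate | CCC(=O)C(C)C(=O)CC(=O)OC | intermediate
26 | 6-ethyl-4-hydroxy-5-methyl-2H-pyran-2-one | CCc1oc(=O)cc(O)c1C | intermediate
27 | (2R)-4-hydroxy-7-methylidene-5-[(2R)-2-methylbutanoyl]-2-(prop-1-en-2-yl)-2,3-dihydro-1-benzofuran-6(7H)-one, the ortho-quinone methide (not isolated) | C=C(C)[C@H]1CC2=C(O1)C(=C)C(=O)C(C(=O)[C@H](C)CC)=C2O | intermediate
28 | 3-{[(2R)-4,6-dihydroxy-5-[(2R)-2-methylbutanoyl]-2-(prop-1-en-2-yl)-2,3-dihydro-1-benzofuran-7-yl]methyl}-6-ethyl-4-hydroxy-5-methyl-2H-pyran-2-one | C=C(C)[C@H]1Cc2c(O)c(C(=O)[C@H](C)CC)c(O)c(Cc3c(O)c(C)c(CC)oc3=O)c2O1 | target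

**Step count**

Total: 13 steps. Longest linear sequence: 9 steps (steps 1, 2, 3, 4, 5, 7, 9, 10, 13).

**Steps most likely to fail**

Step 7. What may go wrong: SN2 instead of SN2′ attack or poor facial selectivity in the copper-catalysed alkylation of the trisubstituted enol ester, or consumption of the organolithium reagents by residues of the first stage before the aryne forms. The fallback uses known reactions, sets out from 7 and comes back to the route at 16. Grignard reagent 10 (from 7 and Mg as in step 7) is added to methacrolein 8 (Et2O, −78 °C) to give racemic 1-[3-bromo-2-fluoro-4,6-bis(methoxymethoxy)phenyl]-3-methylbut-3-en-2-ol F1. Dess–Martin periodinane (CH2Cl2, NaHCO3) oxidises it to 1-[3-bromo-2-fluoro-4,6-bis(methoxymethoxy)phenyl]-3-methylbut-3-en-2-one F2. Corey–Bakshi–Shibata reduction ((S)-2-methyl-CBS-oxazaborolidine, BH3·SMe2, THF, −30 °C, isopropenyl as the large group) should give (2R)-1-[3-bromo-2-fluoro-4,6-bis(methoxymethoxy)phenyl]-3-methylbut-3-en-2-ol F3. n-BuLi (1 equiv), then t-BuLi (2 equiv), THF, −78 to 25 °C, then [CH2=NMe2]I take F3 through 12, 13, 14 and 15 to 16; only the carbon–carbon bond formation is moved out of the annulation.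

Step 9. What may go wrong: proton transfer from the α-position of the hindered Weinreb amide to the hindered aryllithium in place of addition, with incomplete conversion and erosion of the α-centre. The fallback sets out from 16 and 18 and comes back at 20. Amide 18 is reduced with LiAlH4 (THF, −78 °C) to (2R)-2-methylbutanal F4, which is used at once. Aryllithium 19 (from 16 as in step 9) adds to F4 at −78 °C to give (2R)-1-[(2R)-7-[(dimethylamino)methyl]-4,6-bis(methoxymethoxy)-2-(prop-1-en-2-yl)-2,3-dihydro-1-benzofuran-5-yl]-2-methylbutan-1-ol F5 as a mixture at the carbinol carbon. Dess–Martin oxidation of F5 gives 20.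

Step 13. What may go wrong: the quinone methide recombines with dimethylamine, oligomerises or is attacked by the pyrone oxygen faster than by pyrone C3. The fallback alkylates before deprotection, sets out from 20 and comes back at 28. MeI (MeCN, 25 °C) converts 20 into {[(2R)-4,6-bis(methoxymethoxy)-5-[(2R)-2-methylbutanoyl]-2-(prop-1-en-2-yl)-2,3-dihydro-1-benzofuran-7-yl]methyl}trimethylammonium iodide F6. F6 with pyrone 26 and K2CO3 (DMF, 60 °C) gives the C3-benzylated pyrone 3-{[(2R)-4,6-bis(methoxymethoxy)-5-[(2R)-2-methylbutanoyl]-2-(prop-1-en-2-yl)-2,3-dihydro-1-benzofuran-7-yl]methyl}-6-ethyl-4-hydroxy-5-methyl-2H-pyran-2-one F7 with loss of trimethylamine. 2 M HCl in MeOH at 25 °C then removes both methoxymethyl groups to give 28.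

**Further compounds**

F1 | step 7 | 1-[3-bromo-2-fluoro-4,6-bis(methoxymethoxy)phenyl]-3-methylbut-3-en-2-ol (racemic) | C=C(C)C(O)Cc1c(OCOC)cc(OCOC)c(Br)c1F
F2 | step 7 | 1-[3-bromo-2-fluoro-4,6-bis(methoxymethoxy)phenyl]-3-methylbut-3-en-2-one | C=C(C)C(=O)Cc1c(OCOC)cc(OCOC)c(Br)c1F
F3 | step 7 | (2R)-1-[3-bromo-2-fluoro-4,6-bis(methoxymethoxy)phenyl]-3-methylbut-3-en-2-ol | C=C(C)[C@H](O)Cc1c(OCOC)cc(OCOC)c(Br)c1F
F4 | step 9 | (2R)-2-methylbutanal | CC[C@@H](C)C=O
F5 | step 9 | (2R)-1-[(2R)-7-[(dimethylamino)methyl]-4,6-bis(methoxymethoxy)-2-(prop-1-en-2-yl)-2,3-dihydro-1-benzofuran-5-yl]-2-methylbutan-1-ol | C=C(C)[C@H]1Cc2c(OCOC)c(C(O)[C@H](C)CC)c(OCOC)c(CN(C)C)c2O1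
F6 | step 13 | {[(2R)-4,6-bis(methoxymethoxy)-5-[(2R)-2-methylbutanoyl]-2-(prop-1-en-2-yl)-2,3-dihydro-1-benzofuran-7-yl]methyl}trimethylammonium iodide | C=C(C)[C@H]1Cc2c(OCOC)c(C(=O)[C@H](C)CC)c(OCOC)c(C[N+](C)(C)C)c2O1.[I-]
F7 | step 13 | 3-{[(2R)-4,6-bis(methoxymethoxy)-5-[(2R)-2-methylbutanoyl]-2-(prop-1-en-2-yl)-2,3-dihydro-1-benzofuran-7-yl]methyl}-6-ethyl-4-hydroxy-5-methyl-2H-pyran-2-one | C=C(C)[C@H]1Cc2c(OCOC)c(C(=O)[C@H](C)CC)c(OCOC)c(Cc3c(O)c(C)c(CC)oc3=O)c2O1
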